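## Structural features

The target is a eudesmane: a trans-fused decalin in which ring A (C1–C5, C10) and ring B (C5–C10) share the C5–C10 bond, with the angular methyl C14 on the quaternary C10 and an axial hydrogen on C5. Ring A carries four stereocentres in a row: C3 (R, axial α-angelate), C4 (S, tertiary acetate, oxygen equatorial, methyl C15 axial), C5 (R) and C10 (R). The two oxygens are cis, and C14 and C15 are 1,3-diaxial on the β face. Ring B is a 6-en-8-one whose α-carbon C7 bears the 2-hydroperoxypropan-2-yl group (C11–C13). The fragile groups are the tertiary allylic hydroperoxide (hydrides, metals, acid, base), the angelate (Z to E isomerisation) and the C4 acetate, which lies δ to the enone carbonyl and could be expelled after deprotonation at C5. The real difficulty is ring A: a cis-3,4-diol with two different esters on a secondary and a tertiary oxygen, in which the C4 carbinol has the configuration that a methyl nucleophile would not give on a 4-ketone (attack away from axial C14 would put C15 equatorial). The key step exploits this array: an oxygen already on C3 is delivered to C4 while C10 bonds to C5 on the other face of an (E)-C4=C5 alkene, which closes ring A and sets C4 and C5 in one stereospecific anti addition.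

## Logic of the disconnections

**30 to 29.** The O–C11 bond is cut first, together with a shift of the alkene from C6=C7 to C7=C11. The hydroperoxide cannot be carried through any earlier step, and the cut turns ring B into a plain α-isopropylidene ketone. The forward ene reaction must put oxygen on C11, take hydrogen from C6 rather than from C12 or C13, and leave the angelate untouched.

**29 to 28 to 26 and 27.** The two acyl C–O bonds are cut, the tertiary acetate first and then the secondary angelate. Neither ester would survive the enolate chemistry on ring B. This leaves diol 26 and angelic acid 27. The forward steps must acylate the secondary hydroxyl selectively, must not isomerise the Z alkene, and must then force the hindered tertiary hydroxyl to react.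

**26 to 25, then 25 to 23 to 21 and 22.** The diol is masked as cyclic carbonate 25. The C7=C11 bond is then cut by a retro-aldol condensation to ketone 21 and acetone 22, through aldol 23. This removes three carbons and the tetrasubstituted alkene. The forward step must enolise 21 toward C7 and not C9, and must tolerate the carbonate.

**21 to 20 to 18.** Ring B is opened at C6–C7: 21 comes from enone 20 by saturation, and 20 from keto aldehyde 18 by intramolecular aldol condensation. Only the methyl carbon C7 can reach C6 in a six-membered ring, so the regiochemistry is fixed. The result is a monocyclic compound. The aldehyde must cyclise faster than it loses the β-carbonate oxygen or epimerises at C5.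

**18 to 17 to 16 to 15.** No skeletal bond is cut. The aldehyde is traced to a benzyl ether and the methyl ketone to an allyl group. These are the two side chains that are inert to strong acid, which the key step needs. The alkene must be oxidised before the hydrogenolysis.

**15 to 13 (key).** The C5–C10 bond and the O–C4 bond are cut. Ring A, the carbonate ring and three stereocentres (C4, C5, C10) are exchanged for an acyclic triene with one stereocentre. Both trisubstituted alkenes of 13 must be E: C4=C5 for the C4/C5 relationship, and C1=C10 because methyl and allyl are too close in size to be told apart in a relaxed cation, so only the alkene geometry can relay C10. The route to 13 therefore builds the C1=C10 alkene by an E-selective method and not by a non-stabilised ylide.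

**13 to 12 to 10 and 11.** The carbonate C–O bond is cut, then the C8–C9 bond between an allylic bromide and a vinyl nucleophile. This removes the skipped diene. The coupling must occur at the α-carbon with retention of the E geometry.

**10 to 9 to 8 to 6 and 7.** The bromide is traced to a primary allylic alcohol and that to an enoate. The C1=C10 alkene is then cut by cross-metathesis into terminal alkene 6 and methyl methacrylate 7. This reaction is reliably E-selective. The forward sequence must tell a primary from a secondary allylic alcohol.

**6 to 3 and 4.** The C2–C3 bond is cut to enal 3 and an allyl nucleophile 4. This is the step that sets C3, and it must be enantioselective in the R sense.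

**3 to 1 and 2.** The C4=C5 alkene is cut to aldehyde 1 and the stabilised ylide 2. Both are commercial, and the olefination is E-selective.

## Other disconnections considered

**Alternative 1:** The cut removes C5–C10 and C8–C9 together, so ring B comes from a [4+2] cycloaddition and ring A from the four-carbon tether. In the forward direction the acyclic triene A1, which holds a (5E,7E)-1-silyloxydiene and an (E)-nitroalkene, would be heated to give the trans-fused adduct A2.
- In its favour: two rings, the quaternary C10 and the C5/C10 relationship would form in one concerted step whose relative stereochemistry follows from the alkene geometries. A2 already holds the C6=C7 alkene and an oxygen on C8, so removal of the nitro group and oxidation at C8 would lead straight to the 6-en-8-one.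
- Against it here: ring A arrives almost bare, with C4 as a ketal, no C15 and no oxygen on C3. A methyl nucleophile would be expected to add to the unmasked C4 carbonyl from the face away from axial C14 and set the wrong C4 epimer, so the tertiary acetate would need a detour and the axial C3 oxygen a separate oxidation. The absolute sense would rest on remote induction from the chiral ketal, of the handedness appropriate to give A2. The trisubstituted nitroalkene is a sluggish dienophile, and the secondary nitro group must later be removed reductively beside an allylic silyl ether.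
- Comparison: on structure, A2 answers ring B and the ring fusion, whereas the chosen plan answers ring A and leaves ring B to routine carbonyl chemistry. On mechanism, the pericyclic step fixes C10 relative to C5 more firmly than the cationic closure does; on this point the alternative is the better. Its direct delivery of the ring B enone is also better than the five operations the chosen route spends on it. On step economy the gain is probably lost again in ring A.

**Alternative 2:** The cut is the C9–C10 bond. The phenol A3 carries C14 para to the hydroxyl, C15 ortho to it and a diazoketone side chain. It would be decomposed by a chiral dirhodium tetracarboxylate (divalent rhodium); attack of the para carbon on the carbenoid would close ring B and leave ring A as the cross-conjugated dienone A4.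
- In its favour: A3 should be available in very few steps from a simple aromatic, C10 would be set by the catalyst and not by the substrate, and both the C3 and C8 carbonyl groups are in place.
- Against it here: C10 is the only stereocentre made. C3, C4 and C5 are all trigonal in A4, so the sequence would still have to tell two ketones apart, remove the C1=C2 alkene, and add hydrogen to C5 and oxygen to C4 on the α face of a tetrasubstituted alkene. The carbenoid has other outlets (arene cyclopropanation and ring expansion, O–H insertion).
- Comparison: structurally A4 has the skeleton but none of the ring A stereochemistry, which the chosen key step delivers complete. Mechanistically, catalyst-controlled formation of C10 is the equal or the better of the chosen plan on that single centre. On step economy the alternative is clearly better up to the bicyclic core, but the redox and stereochemical corrections that follow would probably cost more than is saved.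

**Alternative 3:** The cut is the C3–C4 bond. The cyclohexane A5 carries the C4 methyl ketone on C5 and a three-carbon aldehyde chain on the quaternary C10. A chiral triazolylidene carbene would turn the aldehyde into an acyl anion equivalent that adds to the ketone and closes ring A as the α-ketol A6.
- In its favour: the tertiary carbinol with C15 and the neighbouring C3 carbonyl form in one bond construction, which maps onto ring A as directly as the chosen step does (equal on this point). The C3 ketone could then be reduced from the equatorial side to the axial alcohol. Ring B and its C8 carbonyl exist before the key step, so no annulation follows it, which is better than the chosen route.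
- Against it here: the required C4 epimer has the methyl axial and syn to C14, the more crowded arrangement, and benzoin addition is reversible, so the catalyst would have to override substrate bias and equilibration. The aldehyde of A5 is enolisable and aldol addition onto the ketone competes. A5 itself needs a multi-step enantioselective synthesis.
- Comparison: on structure both plans build the C3/C4 dioxygenation in the key step. On mechanism the chosen plan takes the C4 configuration from a stereospecific anti addition, the safer source, while the alternative is the better on C10. On step economy the two are probably close.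

Key step: step 8

Assumption: protonation of the C1=C10 alkene and C5–C10 bond formation are taken to be concerted (anti addition across the E alkene in a chair), so that the alkene geometry, not the small size difference between methyl and allyl, decides C10.

## Route

Step 1
Reactants: 1 (benzyloxy)acetaldehyde; 2 2-(triphenylphosphoranylidene)propanal
Product: 3 (2E)-4-(benzyloxy)-2-methylbut-2-enal
Conditions: toluene, 80 °C
Reagents that add atoms: none
Why: Wittig olefination with a formyl-stabilised ylide is E-selective; the conjugated, α-branched product is much less electrophilic than 1, so a second olefination should not compete.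

Step 2
Reactants: 3 (2E)-4-(benzyloxy)-2-methylbut-2-enal; 4 allylmagnesium bromide
Product: 6 (2E,4R)-1-(benzyloxy)-3-methylhepta-2,6-dien-4-ol, via diisopinocampheylborinate 5 (not isolated)
Conditions: (+)-Ipc2BOMe, 4, Et2O, −78 °C to rt; then 3, −78 °C; NaOH, H2O2
Reagents that add atoms: none
Why: Brown allylboration through a chair six-membered transition state; the isopinocampheyl groups derived from (−)-α-pinene direct allyl transfer to the Re face of the aldehyde (the sense that gives (R)-carbinols from aryl and alkenyl aldehydes), which sets C3 as R.

Step 3
Reactants: 6 (2E,4R)-1-(benzyloxy)-3-methylhepta-2,6-dien-4-ol; 7 methyl methacrylate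
Product: 8 methyl (2E,5R,6E)-8-(benzyloxy)-5-hydroxy-2,6-dimethylocta-2,6-dienoate
Conditions: second-generation Hoveyda–Grubbs catalyst (3 mol %), 7 (10 equiv), CH2Cl2, 40 °C
Reagents that add atoms: none
Why: Olefin cross-metathesis of a terminal alkene with a 1,1-disubstituted acrylate gives the trisubstituted enoate under thermodynamic control as the E isomer; the trisubstituted allylic-ether alkene is inert and the free hydroxyl is tolerated.

Step 4
Reactants: 8 methyl (2E,5R,6E)-8-(benzyloxy)-5-hydroxy-2,6-dimethylocta-2,6-dienoate
Product: 9 (2E,5R,6E)-8-(benzyloxy)-2,6-dimethylocta-2,6-diene-1,5-diol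
Conditions: iBu2AlH (3.3 equiv), CH2Cl2, −78 to 0 °C
Reagents that add atoms: none
Why: Hydride reduction of the enoate with an aluminium hydride goes 1,2 to the allylic alcohol without touching the alkene geometry.

Step 5
Reactants: 9 (2E,5R,6E)-8-(benzyloxy)-2,6-dimethylocta-2,6-diene-1,5-diol
Product: 10 (2E,4R,6E)-1-(benzyloxy)-8-bromo-3,7-dimethylocta-2,6-dien-4-ol
Conditions: CBr4 (1.1 equiv), PPh3 (1.15 equiv), CH2Cl2, −30 to 0 °C
Reagents that add atoms: tetrabromomethane BrC(Br)(Br)Br
Why: Appel bromination; the unhindered primary allylic alkoxyphosphonium ion forms and is displaced far faster than the one at the secondary carbinol flanked by a methyl-bearing alkene, so one equivalent at low temperature should react at C9 only.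

Step 6
Reactants: 10 (2E,4R,6E)-1-(benzyloxy)-8-bromo-3,7-dimethylocta-2,6-dien-4-ol; 11 vinylmagnesium bromide
Product: 12 (2E,4R,6E)-1-(benzyloxy)-3,7-dimethyldeca-2,6,9-trien-4-ol
Conditions: 11 (2.5 equiv), Li2CuCl4 (5 mol %), THF, −78 to −20 °C
Reagents that add atoms: none
Why: Copper-catalysed Grignard coupling at a primary allylic bromide (Kochi-type) proceeds at the α-carbon with retention of the E alkene; the first equivalent of 11 only forms the magnesium alkoxide, which is a spectator.

Step 7
Reactants: 12 (2E,4R,6E)-1-(benzyloxy)-3,7-dimethyldeca-2,6,9-trien-4-ol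
Product: 13 (2E,4R,6E)-1-(benzyloxy)-3,7-dimethyldeca-2,6,9-trien-4-yl tert-butyl carbonate
Conditions: LiN(SiMe3)2 (1.05 equiv), THF, −78 °C; Boc2O, −78 to 0 °C
Reagents that add atoms: di-tert-butyl dicarbonate CC(C)(C)OC(=O)OC(=O)OC(C)(C)C
Why: O-acylation of the lithium alkoxide with Boc2O is clean for a hindered secondary alcohol and avoids the symmetric carbonates that amine catalysis can give.

Step 8
Reactants: 13 (2E,4R,6E)-1-(benzyloxy)-3,7-dimethyldeca-2,6,9-trien-4-yl tert-butyl carbonate
Product: 15 (3aS,4S,5R,7aR)-4-[(benzyloxy)methyl]-3a,5-dimethyl-5-(prop-2-en-1-yl)hexahydro-1,3-benzodioxol-2-one, via tert-butoxydioxolanylium ion 14 (not isolated)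
Conditions: HNTf2 (10 mol %), CH2Cl2 (0.01 M), −78 to −40 °C
Reagents that add atoms: none
Why: The acid protonates C1 of the electron-rich C1=C10 alkene; C5 of the C4=C5 alkene attacks the developing C10 cation and the carbonyl oxygen of the C3 carbonate adds to C4 on the opposite face, giving ion 14, which loses isobutene and returns the proton. The closest known reaction type is the acid-induced cation–olefin cyclisation terminated by a tert-butyl carbonate, related to halonium- and epoxide-initiated carbonate cyclisations. Ring A closes 6-endo-trig (both carbons of the C4=C5 alkene end up in the ring) through a chair; the carbonate ring closes 5-exo-trig at C4. C4 and C5 are set relative to each other by anti addition across the E alkene, which puts O4 equatorial and C15 axial, trans-diaxial to H5. Their absolute sense comes from C3: the carbonate can only reach C4 on the face of the C3–O bond, so the chair with that bond axial is the one that reacts and the new ring is cis-fused. C10 is set by the E geometry of C1=C10 under concerted anti addition of the proton and C5: C9, trans to C2 on the alkene, becomes equatorial and C14 axial, syn to C15. The step needs site-selective protonation, which the substrate secures because C4=C5 is deactivated by two allylic oxygens and the vinyl group is only monosubstituted. It also needs capture to win over proton loss, which the neighbouring carbonate, dilution and low temperature favour.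

Step 9
Reactants: 15 (3aS,4S,5R,7aR)-4-[(benzyloxy)methyl]-3a,5-dimethyl-5-(prop-2-en-1-yl)hexahydro-1,3-benzodioxol-2-one
Product: 16 the 5-(2-oxopropyl) analogue of 15 (methyl ketone at C8; all four ring stereocentres as in 15)
Conditions: PdCl2 (10 mol %), CuCl (1 equiv), O2 (1 atm), DMF/H2O (7:1), rt
Reagents that add atoms: water O
Why: Tsuji–Wacker oxidation; Markovnikov hydroxypalladation of the only alkene gives the methyl ketone, and the benzyl ether and carbonate are inert.

Step 10
Reactants: 16 the 5-(2-oxopropyl) analogue of 15
Product: 17 the 4-(hydroxymethyl)-5-(2-oxopropyl) compound (C6 primary alcohol; ring stereocentres as in 15)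
Conditions: H2 (1 atm), 10% Pd/C, EtOAc, rt
Reagents that add atoms: none
Why: Hydrogenolysis of the benzyl ether under neutral conditions, so the carbonate cannot migrate to the new hydroxyl; any lactol formed with the ketone is in equilibrium with 17 and harmless.

Step 11
Reactants: 17 the 4-(hydroxymethyl)-5-(2-oxopropyl) compound
Product: 18 the 4-formyl-5-(2-oxopropyl) compound (C6 aldehyde; ring stereocentres as in 15)
Conditions: Dess–Martin periodinane, CH2Cl2, 0 °C to rt
Reagents that add atoms: none
Why: Dess–Martin oxidation is non-basic, so the aldehyde with its β-carbonate oxygen is formed without enolisation; it is used directly.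

Step 12
Reactants: 18 the 4-formyl-5-(2-oxopropyl) compound
Product: 20 (3R,4S,5R,10R)-3α,4α-carbonyldioxy-11,12,13-trinoreudesm-6-en-8-one, via 6-hydroxy ketone 19 (not isolated)
Conditions: Bn2NH·CF3CO2H (0.3 equiv), toluene, 50 °C
Reagents that add atoms: none
Why: Intramolecular aldol condensation under buffered amine-salt catalysis, 6-(enolendo)-exo-trig; only C7 can reach C6 in a six-membered ring (C9 would give a four-membered one). The equatorial C4–O bond lies in the plane of any C5 enol or enamine, so β-elimination is stereoelectronically slow.

Step 13
Reactants: 20 (3R,4S,5R,10R)-3α,4α-carbonyldioxy-11,12,13-trinoreudesm-6-en-8-one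
Product: 21 (3R,4S,5R,10R)-3α,4α-carbonyldioxy-11,12,13-trinoreudesman-8-one
Conditions: H2 (1 atm), 10% Pd/C, EtOAc, rt
Reagents that add atoms: none
Why: Heterogeneous hydrogenation of the disubstituted enone alkene; no stereocentre is created and the ketone and carbonate are not reduced.

Step 14
Reactants: 21 (3R,4S,5R,10R)-3α,4α-carbonyldioxy-11,12,13-trinoreudesman-8-one; 22 acetone
Product: 23 3α,4α-carbonyldioxy-11-hydroxyeudesman-8-one (C7 epimers, of no consequence)
Conditions: LiN(iPr)2 (1.1 equiv), THF, −78 °C; ZnCl2 (1.2 equiv); 22 (5 equiv), −78 to −40 °C
Reagents that add atoms: none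
Why: Kinetic deprotonation occurs at C7, because C9 is a neopentyl methylene next to the quaternary C10; the zinc enolate adds to acetone (directed aldol addition) with less proton transfer and retro-aldol than the lithium enolate.

Step 15
Reactants: 23 3α,4α-carbonyldioxy-11-hydroxyeudesman-8-one
Product: 25 (3R,4S,5R,10R)-3α,4α-carbonyldioxyeudesm-7(11)-en-8-one, via tertiary mesylate 24 (not isolated)
Conditions: MsCl, Et3N, CH2Cl2, 0 °C to rt; DBU (0.2 equiv), rt
Reagents that add atoms: none
Why: Mesylation of the tertiary alcohol through sulfene, then E1cB elimination through the C7 enolate, gives the conjugated tetrasubstituted alkene; DBU equilibrates any isopropenyl isomer into conjugation.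

Step 16
Reactants: 25 (3R,4S,5R,10R)-3α,4α-carbonyldioxyeudesm-7(11)-en-8-one
Product: 26 (3R,4S,5R,10R)-3α,4α-dihydroxyeudesm-7(11)-en-8-one
Conditions: K2CO3 (0.3 equiv), MeOH, 0 °C to rt
Reagents that add atoms: none
Why: Base-catalysed methanolysis (transesterification) of the cyclic carbonate; at this stage C6 is saturated, so no oxygen sits where an enolate could expel it.

Step 17
Reactants: 26 (3R,4S,5R,10R)-3α,4α-dihydroxyeudesm-7(11)-en-8-one; 27 angelic acid, (2Z)-2-methylbut-2-enoic acid
Product: 28 (3R,4S,5R,10R)-3α-angeloyloxy-4α-hydroxyeudesm-7(11)-en-8-one
Conditions: 27, 2,4,6-trichlorobenzoyl chloride, Et3N, toluene, rt; then 26, 80 °C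
Reagents that add atoms: none
Why: Yamaguchi-type mixed-anhydride esterification without a nucleophilic catalyst, which avoids the addition–elimination pathway that turns angelates into tiglates; only the secondary hydroxyl is acylated, the tertiary one being too hindered.

Step 18
Reactants: 28 (3R,4S,5R,10R)-3α-angeloyloxy-4α-hydroxyeudesm-7(11)-en-8-one
Product: 29 (3R,4S,5R,10R)-4α-acetoxy-3α-angeloyloxyeudesm-7(11)-en-8-one
Conditions: Ac2O, Sc(OTf)3 (5 mol %), MeCN, −20 °C
Reagents that add atoms: acetic anhydride CC(=O)OC(C)=O
Why: Lewis-acid-catalysed acylation with Ac2O acetylates tertiary alcohols at low temperature, where the angelate and the enone should be left alone.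

Step 19
Reactants: 29 (3R,4S,5R,10R)-4α-acetoxy-3α-angeloyloxyeudesm-7(11)-en-8-one
Product: 30 (3R,4S,5R,10R)-4α-acetoxy-3α-angeloyloxy-11-hydroperoxyeudesm-6-en-8-one (target)
Conditions: O2, tetraphenylporphyrin (1 mol %), visible light (λ > 500 nm), CH2Cl2, −20 °C
Reagents that add atoms: dioxygen O=O
Why: Schenck ene reaction of singlet oxygen; with an s-cis enone the oxygen adds to the β-carbon C11 and the hydrogen comes from the group geminal to the carbonyl (axial H on C6), which moves the alkene to C6=C7 in conjugation. The electron-poor angelate reacts much more slowly, the sensitiser triplet is too low to isomerise it, and C11 is not stereogenic.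

## Compound list

1 | (benzyloxy)acetaldehyde | O=CCOCc1ccccc1 | starting material
2 | 2-(triphenylphosphoranylidene)propanal | CC(C=O)=P(c1ccccc1)(c1ccccc1)c1ccccc1 | starting material
3 | (2E)-4-(benzyloxy)-2-methylbut-2-enal | O=C/C(C)=C/COCc1ccccc1 | intermediate
4 | allylmagnesium bromide | C=CC[Mg]Br | starting material
5 | O-diisopinocampheylborinate of 6 | c1ccccc1COC/C=C(\C)[C@H](OB([C@H]2C[C@H]3C[C@H](C3(C)C)[C@@H]2C)[C@H]2C[C@H]3C[C@H](C3(C)C)[C@@H]2C)CC=C | intermediate (not isolated)
6 | (2E,4R)-1-(benzyloxy)-3-methylhepta-2,6-dien-4-ol | c1ccccc1COC/C=C(\C)[C@H](O)CC=C | intermediate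
7 | methyl methacrylate | C=C(C)C(=O)OC | starting material
8 | methyl (2E,5R,6E)-8-(benzyloxy)-5-hydroxy-2,6-dimethylocta-2,6-dienoate | c1ccccc1COC/C=C(\C)[C@H](O)C/C=C(\C)C(=O)OC | intermediate
9 | (2E,5R,6E)-8-(benzyloxy)-2,6-dimethylocta-2,6-diene-1,5-diol | c1ccccc1COC/C=C(\C)[C@H](O)C/C=C(\C)CO | intermediate
10 | (2E,4R,6E)-1-(benzyloxy)-8-bromo-3,7-dimethylocta-2,6-dien-4-ol | c1ccccc1COC/C=C(\C)[C@H](O)C/C=C(\C)CBr | intermediate
11 | vinylmagnesium bromide | C=C[Mg]Br | starting material
12 | (2E,4R,6E)-1-(benzyloxy)-3,7-dimethyldeca-2,6,9-trien-4-ol | c1ccccc1COC/C=C(\C)[C@H](O)C/C=C(\C)CC=C | intermediate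
13 | (2E,4R,6E)-1-(benzyloxy)-3,7-dimethyldeca-2,6,9-trien-4-yl tert-butyl carbonate | c1ccccc1COC/C=C(\C)[C@H](OC(=O)OC(C)(C)C)C/C=C(\C)CC=C | intermediate (key-step precursor)
14 | 2-tert-butoxy-1,3-dioxolan-2-ylium ion cis-fused to ring A at C3/C4 | CC(C)(C)O[C+]1O[C@@H]2CC[C@](C)(CC=C)[C@@H](COCc3ccccc3)[C@]2(C)O1 | intermediate (not isolated)
15 | (3aS,4S,5R,7aR)-4-[(benzyloxy)methyl]-3a,5-dimethyl-5-(prop-2-en-1-yl)hexahydro-1,3-benzodioxol-2-one | O=C1O[C@@H]2CC[C@](C)(CC=C)[C@@H](COCc3ccccc3)[C@]2(C)O1 | intermediate (key-step product)
16 | 4-[(benzyloxy)methyl]-3a,5-dimethyl-5-(2-oxopropyl)hexahydro-1,3-benzodioxol-2-one, configuration as 15 | O=C1O[C@@H]2CC[C@](C)(CC(C)=O)[C@@H](COCc3ccccc3)[C@]2(C)O1 | intermediate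
17 | 4-(hydroxymethyl)-3a,5-dimethyl-5-(2-oxopropyl)hexahydro-1,3-benzodioxol-2-one, configuration as 15 | O=C1O[C@@H]2CC[C@](C)(CC(C)=O)[C@@H](CO)[C@]2(C)O1 | intermediate
18 | 3a,5-dimethyl-2-oxo-5-(2-oxopropyl)hexahydro-1,3-benzodioxole-4-carbaldehyde, configuration as 15 | O=C1O[C@@H]2CC[C@](C)(CC(C)=O)[C@@H](C=O)[C@]2(C)O1 | intermediate
19 | 3α,4α-carbonyldioxy-6-hydroxy-11,12,13-trinoreudesman-8-one (C6 epimers) | O=C1O[C@@H]2CC[C@]3(C)CC(=O)CC(O)[C@H]3[C@]2(C)O1 | intermediate (not isolated)
20 | (3R,4S,5R,10R)-3α,4α-carbonyldioxy-11,12,13-trinoreudesm-6-en-8-one | O=C1O[C@@H]2CC[C@]3(C)CC(=O)C=C[C@H]3[C@]2(C)O1 | intermediate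
21 | (3R,4S,5R,10R)-3α,4α-carbonyldioxy-11,12,13-trinoreudesman-8-one | O=C1O[C@@H]2CC[C@]3(C)CC(=O)CC[C@H]3[C@]2(C)O1 | intermediate
22 | acetone | CC(C)=O | starting material
23 | 3α,4α-carbonyldioxy-11-hydroxyeudesman-8-one (C7 epimers) | O=C1O[C@@H]2CC[C@]3(C)CC(=O)C(C(C)(C)O)C[C@H]3[C@]2(C)O1 | intermediate
24 | 11-methanesulfonate of 23 | O=C1O[C@@H]2CC[C@]3(C)CC(=O)C(C(C)(C)OS(C)(=O)=O)C[C@H]3[C@]2(C)O1 | intermediate (not isolated)
25 | (3R,4S,5R,10R)-3α,4α-carbonyldioxyeudesm-7(11)-en-8-one | O=C1O[C@@H]2CC[C@]3(C)CC(=O)C(=C(C)C)C[C@H]3[C@]2(C)O1 | intermediate
26 | (3R,4S,5R,10R)-3α,4α-dihydroxyeudesm-7(11)-en-8-one | O[C@@H]1CC[C@]2(C)CC(=O)C(=C(C)C)C[C@H]2[C@]1(C)O | intermediate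
27 | angelic acid, (2Z)-2-methylbut-2-enoic acid | C/C=C(/C)C(=O)O | starting material
28 | (3R,4S,5R,10R)-3α-angeloyloxy-4α-hydroxyeudesm-7(11)-en-8-one | C/C=C(/C)C(=O)O[C@@H]1CC[C@]2(C)CC(=O)C(=C(C)C)C[C@H]2[C@]1(C)O | intermediate
29 | (3R,4S,5R,10R)-4α-acetoxy-3α-angeloyloxyeudesm-7(11)-en-8-one | C/C=C(/C)C(=O)O[C@@H]1CC[C@]2(C)CC(=O)C(=C(C)C)C[C@H]2[C@]1(C)OC(C)=O | intermediate
30 | (3R,4S,5R,10R)-4α-acetoxy-3α-angeloyloxy-11-hydroperoxyeudesm-6-en-8-one | C/C=C(/C)C(=O)O[C@@H]1CC[C@]2(C)CC(=O)C(C(C)(C)OO)=C[C@H]2[C@]1(C)OC(C)=O | target

## Step count and least certain steps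

Total step count: 19. Longest linear sequence: 19 steps (1 to 30; the route is linear, and 2, 4, 7, 11, 22 and 27 are commercial).

**Step 8 (key step).** The most likely failure is loss of stereocontrol at C10: if protonation gives a free cation that relaxes before C5 attacks, methyl and allyl are not distinguished. Other risks are proton loss from C10 toward C9 (isomerisation of the skipped diene into conjugation) and acid cleavage of the tert-butyl carbonate before ring closure, because the C4=C5 alkene is a weak nucleophile. The fallback makes the initiation stereospecific with an epoxide and sets out from 13. Shi epoxidation (D-fructose-derived ketone, KHSO5, buffered MeCN/dimethoxymethane, 0 °C) should epoxidise only the electron-rich C1=C10 alkene, under reagent control, to the (6R,7R)-epoxide of 13 F1. BF3·OEt2 in CH2Cl2 at −78 °C then opens the epoxide at C10 with backside attack by C5 and carbonate capture at C4 (the known epoxide-initiated cyclisation terminated by a tert-butyl carbonate), giving the 1β-hydroxy analogue of 15 F2. Barton–McCombie deoxygenation through the imidazole-1-carbothioate of F2 F3 (thiocarbonyldiimidazole, then Bu3SnH, AIBN, toluene, 90 °C) removes the hydroxyl and returns to the route at 15.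

**Step 12.** The aldehyde of 18 has a carbonate oxygen on its β-carbon; enolisation or enamine formation at C5 could lead to elimination across C4–C5 or to epimerisation before the aldol closure occurs. The fallback avoids the aldehyde and sets out from 17. Iodination (I2, PPh3, imidazole) gives the primary iodide of 17 F4. The kinetic enolate of the methyl ketone (LiN(SiMe3)2, THF/DMPU, −78 to 0 °C) is then alkylated intramolecularly at C7 (6-(enolendo)-exo-tet). This displacement is hindered, which is why it is the reserve. It comes back to the route at 21 and bypasses 18 to 20.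

**Step 14.** Proton transfer from acetone to the enolate, retro-aldol on warming, enolisation toward C9, or attack of the amide base on the carbonate could all lower the return of 23. The fallback replaces the metal enolate by a Mukaiyama aldol and sets out from 21. LiN(SiMe3)2 and Me3SiCl give the C7=C8 trimethylsilyl enol ether of 21 F5, which adds to acetone under TiCl4 in CH2Cl2 at −78 °C as a titanium chelate that does not revert. It comes back to the route at 23.

**Step 5.** Bromination may lose site selectivity if the secondary allylic hydroxyl is also activated, with substitution or allylic transposition at C3. The fallback protects that hydroxyl and sets out from 8. Silylation (tBuMe2SiCl, imidazole) gives the tert-butyldimethylsilyl ether of 8 F6. Reduction with iBu2AlH gives the silyl-protected primary allylic alcohol F7. CBr4/PPh3 gives the silyl-protected allylic bromide F8. Coupling with 11 and Li2CuCl4 gives the silyl ether of 12 F9. Bu4NF removes the silyl group and returns to the route at 12.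

**Step 17.** The Z alkene of the angeloyl group may isomerise to the E (tigloyl) form during activation or acyl transfer at 80 °C, and the axial hydroxyl next to a quaternary carbon may acylate slowly. The fallback builds the Z alkene on the ester and sets out from 26. Esterification with 2-[bis(2,2,2-trifluoroethoxy)phosphoryl]propanoic acid (DCC, catalytic DMAP) gives the 3-O-phosphonopropanoate of 26 F10. Still–Gennari olefination (KN(SiMe3)2, 18-crown-6, THF, −78 °C, then acetaldehyde) is expected to deprotonate only the much more acidic phosphonate and to give the Z enoate. It returns to the route at 28.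

## Further compounds

F1 | step 8 | (2E,4R)-1-(benzyloxy)-3-methyl-5-[(2R,3R)-3-methyl-3-(prop-2-en-1-yl)oxiran-2-yl]pent-2-en-4-yl tert-butyl carbonate | c1ccccc1COC/C=C(\C)[C@H](OC(=O)OC(C)(C)C)C[C@H]1O[C@]1(C)CC=C
F2 | step 8 | 1β-hydroxy analogue of 15 (equatorial hydroxyl on C1, eudesmane numbering) | O=C1O[C@@H]2C[C@@H](O)[C@](C)(CC=C)[C@@H](COCc3ccccc3)[C@]2(C)O1
F3 | step 8 | O-(C1) 1H-imidazole-1-carbothioate of F2 | O=C1O[C@@H]2C[C@@H](OC(=S)n3ccnc3)[C@](C)(CC=C)[C@@H](COCc4ccccc4)[C@]2(C)O1
F4 | step 12 | 4-(iodomethyl)-3a,5-dimethyl-5-(2-oxopropyl)hexahydro-1,3-benzodioxol-2-one, configuration as 15 | O=C1O[C@@H]2CC[C@](C)(CC(C)=O)[C@@H](CI)[C@]2(C)O1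
F5 | step 14 | C7=C8 trimethylsilyl enol ether of 21 | O=C1O[C@@H]2CC[C@]3(C)CC(O[Si](C)(C)C)=CC[C@H]3[C@]2(C)O1
F6 | step 5 | methyl (2E,5R,6E)-8-(benzyloxy)-5-[(tert-butyldimethylsilyl)oxy]-2,6-dimethylocta-2,6-dienoate | c1ccccc1COC/C=C(\C)[C@H](O[Si](C)(C)C(C)(C)C)C/C=C(\C)C(=O)OC
F7 | step 5 | (2E,5R,6E)-8-(benzyloxy)-5-[(tert-butyldimethylsilyl)oxy]-2,6-dimethylocta-2,6-dien-1-ol | c1ccccc1COC/C=C(\C)[C@H](O[Si](C)(C)C(C)(C)C)C/C=C(\C)CO
F8 | step 5 | tert-butyldimethylsilyl ether of 10 | c1ccccc1COC/C=C(\C)[C@H](O[Si](C)(C)C(C)(C)C)C/C=C(\C)CBr
F9 | step 5 | tert-butyldimethylsilyl ether of 12 | c1ccccc1COC/C=C(\C)[C@H](O[Si](C)(C)C(C)(C)C)C/C=C(\C)CC=C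
F10 | step 17 | 3-O-{2-[bis(2,2,2-trifluoroethoxy)phosphoryl]propanoyl} derivative of 26 | CC(C(=O)O[C@@H]1CC[C@]2(C)CC(=O)C(=C(C)C)C[C@H]2[C@]1(C)O)P(=O)(OCC(F)(F)F)OCC(F)(F)F
A1 | alternative 1 | trans-4,5-dimethyl-2-[(4E)-4-methyl-5-nitropent-4-en-1-yl]-2-[(1E,3E)-4-(triisopropylsilyloxy)buta-1,3-dien-1-yl]-1,3-dioxolane (one enantiomer; ketal drawn without its configuration here and in A2) | [O-][N+](=O)/C=C(\C)CCCC1(OC(C)C(C)O1)/C=C/C=C/O[Si](C(C)C)(C(C)C)C(C)C
A2 | alternative 1 | trans-fused 9-nitro-8-(triisopropylsilyloxy)-10-methyldecal-6-en-4-one threo-butane-2,3-diyl ketal (eudesmane numbering) | C1CC[C@]2(C)[C@@H]([N+](=O)[O-])[C@@H](O[Si](C(C)C)(C(C)C)C(C)C)C=C[C@H]2C13OC(C)C(C)O3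
A3 | alternative 2 | 1-diazo-4-(3-hydroxy-2,6-dimethylphenyl)butan-2-one | Cc1ccc(O)c(C)c1CCC(=O)C=[N+]=[N-]
A4 | alternative 2 | (4aS)-1,4a-dimethyl-4a,5,7,8-tetrahydronaphthalene-2,6-dione | CC1=C2CCC(=O)C[C@@]2(C)C=CC1=O
A5 | alternative 3 | 3-(8-acetyl-7-methyl-1,4-dioxaspiro[4.5]decan-7-yl)propanal, acetyl and methyl cis | O=CCC[C@]1(C)CC2(OCCO2)CC[C@H]1C(C)=O
A6 | alternative 3 | 4α-hydroxy-4β,10β-dimethyl-5α-decalin-3,8-dione 8-ethylene ketal (eudesmane numbering) | O=C1CC[C@]2(C)CC3(OCCO3)CC[C@H]2[C@]1(C)O
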